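**Numbering used throughout**

1 = 4-methoxy-2-methylbenzoic acid; 2 = 5-bromo-4-methoxy-2-methylbenzoic acid; 3 = 4-hydroxy-2,5-dimethylbenzoic acid; 4 = benzyl 4-hydroxy-2,5-dimethylbenzoate; 5 = acid chloride of 2; 6 = bromo depside benzyl ester; 7 = depside dibenzyl ester; 8 = 2,2'-dideoxysquamatic acid; 9 = squamatic acid.

## Analysis of the target

Squamatic acid (9) is a depside: two benzene rings, each with five substituents, joined by one aryl ester between the ring A carbonyl C7 and the oxygen on C4' of ring B. Ring A is numbered C1 (bearing C7), C2 (OH), C3 (COOH), C4 (OCH3), C5 (H), C6 (CH3); ring B is numbered C1' (COOH), C2' (OH), C3' (CH3), C4' (ester O), C5' (H), C6' (CH3). There is no stereocentre and no stereogenic axis, so the problem is one of substitution pattern and functional-group differentiation. The sensitive groups are the aryl ester, which hydroxide, alkoxides and amines cleave, and the two salicylic acid units, which lose CO2 on strong heating or in hot acid. The difficulty lies mainly in ring A: its two carboxyl carbons must end in different states (C7 esterified, the C3 carboxyl free), and a conventional route carries two phenolic oxygens of which only the one on C4 is methylated. A conventional route must also esterify an acid with two ortho substituents. The plan rests on the fact that each phenol is ortho to a free carboxyl whose other ortho carbon is already substituted: C2–OH beside the C3 carboxyl (C4 bears OCH3) and C2'–OH beside the C1' carboxyl (C6' bears CH3). In the compound without both hydroxyls (8), C2 and C2' are therefore the only hydrogen-bearing ring carbons that a carboxylate can reach.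

## Retrosynthetic reasoning

**9 to 8.** The C2–O and C2'–O bonds are cut. They are the only bonds whose removal takes every phenol out of the synthesis, and each lies ortho to a free acid that can steer a metal to that carbon. This removes phenol protection and selective O-methylation, and lets the ester be made on an acid with one ortho substituent. The forward step is an aerobic, carboxylate-directed C–H oxidation that must act twice in one molecule, at C–H bonds flanked on both sides, without cleaving the aryl ester or expelling CO2.

**8 to 7.** Both acids are masked as benzyl esters. Hydrogenolysis is neutral and reductive, which the aryl ester tolerates, and one operation frees both acids.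

**7 to 6.** The bond between C3 and its carboxyl carbon is cut, leaving bromine on C3. This way the two carboxyl carbons of ring A never exist in the same state: C7 is already the aryl ester when the C3 carboxyl is created, directly as its benzyl ester, by carbonylation of the bromide. The forward step must insert into an electron-rich C–Br bond ortho to OCH3 and must not let the alcohol exchange into the depside ester.

**6 to 2 and 4, through 5.** The depside bond C7–O(C4') is cut into the ring A acid 2, activated as acid chloride 5, and the ring B phenol 4. This is the only cut that gives two halves of similar size. At this stage the acyl carbon has a single ortho neighbour (the C6 methyl), so acylation of the moderately hindered phenol needs no special activation.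

**2 to 1.** The C3–Br bond is cut (position 5 of acid 1 in benzoic acid numbering). Electrophilic bromination should go there: the position is ortho to OCH3, para to the methyl group and meta to the carboxyl, while the other position ortho to OCH3 is wedged between two substituents.

**4 to 3.** The benzyl ester of ring B is cut back to the hydroxy acid 3. The forward alkylation must distinguish carboxylate from phenol, which a weak base should achieve.

## Alternatives that were turned down

**Alternative 1:** Ring A is disconnected at C1–C6 and unravelled to a linear chain already esterified to ring B, the aryl 3,5,7-trioxooctanoate A1.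
- Forward key step: mild base would make the chain methylene next to the ester (the future C1) add to the terminal methyl ketone (the future C6). Dehydration and enolisation would give the orsellinate depside A2.
- For it: the route follows the biosynthesis, needs no arene substitution chemistry for ring A, and has the depside ester in place before ring A exists, so no doubly ortho-substituted acid is esterified.
- Against it: A2 lacks the C3 carboxyl and the C4 methyl ether. Carboxylation at C3 in competition with C5, methylation of C4–OH in preference to C2–OH, and removal of two benzyl groups must follow, roughly four steps. In A1 the aryloxide is a good leaving group, so C-acylation or ketene formation with loss of the ring B phenoxide competes with the aldol.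
- Comparison: on precedent this alternative is stronger, because aldol aromatisation of triketo esters is an established reaction class. The chosen plan offers instead a key step that delivers 9 itself and halves that contain no phenol.

**Alternative 2:** Both C–COOH bonds (C3–C and C1'–C) are cut last, back to the diiodo depside A3 with both phenols benzylated.
- Forward key step: cathodic reductive carboxylation (NiBr2 with a bipyridine ligand, sacrificial magnesium anode) would turn each C–I bond into C–COOH and give A4. Hydrogenolysis of the two benzyl ethers would then give 9.
- For it: both acids arrive free and late, so no acid protecting group is needed and decarboxylation is no concern earlier. Reductive carboxylation of aryl iodides is a known reaction type, so this key step is better founded than the chosen one.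
- Against it: each iodide has two ortho substituents (C3 between the benzyloxy group and OCH3, C1' between the benzyloxy group and CH3), where oxidative addition and carboxylation are slow and hydrodeiodination takes over. The aryl ester must survive reducing conditions and nucleophilic arylmetal species. A3 can only be made by solving the phenol differentiation, selective methylation and regioselective iodination that the chosen plan removes.
- Comparison: it needs one step after its key step; the chosen plan needs none and uses much simpler halves.

**Alternative 3:** Ring A is cut at C5–C6 and C1–C2 into the ring B aryl but-2-ynoate A5 and the trioxygenated silyl ketene acetal diene A6.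
- Forward key step: heating would give a 1,4-cyclohexadiene by [4+2] cycloaddition, the CH2 terminus of A6 bonding to the methyl-bearing alkyne carbon. Loss of the benzyloxy group from C2 with a C5 hydrogen, then desilylation on work-up, would give A7. One hydrogenolysis of three benzyl groups would give 9.
- For it: all five substituents of ring A are placed in one step with regiochemistry set by the polarity of the partners, and the methyl ether arrives inside the diene. In convergence and in steps after the key step (one) it is about as good as the chosen plan.
- Against it: A6 is a push–pull diene with an ester on an inner carbon and a fully substituted ketene acetal terminus, so it is hard to prepare and a weak diene. A5 is a β-methyl ynoate, a sluggish dienophile whose aryl ester invites conjugate addition and acyl transfer at the temperature needed. Ring B must still be made with its two phenols told apart.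
- Comparison: its risk is spread over diene synthesis and cycloaddition. The chosen plan puts one risk in the last step, after five routine steps from two simple benzoic acids.

Key step: step 6

Remark on the chemistry: C3 of ring A is position 5 of acid 1 in benzoic acid numbering. In step 6 benzoquinone is treated as a ligand that is not consumed, so O2 is the only oxidant in the balanced equation.

## Route

Step 1
Reactants: 1 4-methoxy-2-methylbenzoic acid
Product: 2 5-bromo-4-methoxy-2-methylbenzoic acid
Conditions: Br2, AcOH, rt
Reagents that add atoms: bromine, BrBr
Why: Electrophilic aromatic bromination; OCH3 is the strongest director, and of its two ortho positions only position 5 is unhindered, para to the methyl group and meta to the carboxyl.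

Step 2
Reactants: 3 4-hydroxy-2,5-dimethylbenzoic acid
Product: 4 benzyl 4-hydroxy-2,5-dimethylbenzoate
Conditions: BnBr, KHCO3, DMF, 40 °C
Reagents that add atoms: benzyl bromide, BrCc1ccccc1
Why: SN2 alkylation of the carboxylate; KHCO3 deprotonates the acid but leaves the far less acidic phenol largely protonated, so only the carboxylate should be alkylated.

Step 3
Reactants: 2 5-bromo-4-methoxy-2-methylbenzoic acid; 4 benzyl 4-hydroxy-2,5-dimethylbenzoate
Product: 6 benzyl 4-[(5-bromo-4-methoxy-2-methylbenzoyl)oxy]-2,5-dimethylbenzoate, via acid chloride 5 (not isolated)
Conditions: (COCl)2, DMF (cat.), CH2Cl2, 0 °C to rt; then 4, Et3N, DMAP (cat.), CH2Cl2, 0 °C to rt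
Reagents that add atoms: none
Why: Acid chloride formation followed by DMAP-catalysed acylation of the phenol through an N-acylpyridinium ion; the acyl carbon has one ortho substituent only, and the benzyl ester and aryl bromide are inert.

Step 4
Reactants: 6 benzyl 4-[(5-bromo-4-methoxy-2-methylbenzoyl)oxy]-2,5-dimethylbenzoate
Product: 7 benzyl 5-({4-[(benzyloxy)carbonyl]-2,5-dimethylphenoxy}carbonyl)-2-methoxy-4-methylbenzoate
Conditions: Pd(OAc)2 (3 mol%), Xantphos (6 mol%), CO (1 atm), BnOH (3 equiv), Et3N, toluene, 80 °C
Reagents that add atoms: carbon monoxide, [C-]#[O+]; benzyl alcohol, OCc1ccccc1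
Why: Palladium-catalysed alkoxycarbonylation of an aryl bromide: oxidative addition of zerovalent palladium into C–Br, CO insertion to the acylpalladium species, and alcoholysis by benzyl alcohol. With a tertiary amine as the only base no benzyloxide forms, which should spare the aryl ester.

Step 5
Reactants: 7 benzyl 5-({4-[(benzyloxy)carbonyl]-2,5-dimethylphenoxy}carbonyl)-2-methoxy-4-methylbenzoate
Product: 8 2,2'-dideoxysquamatic acid, 5-[(4-carboxy-2,5-dimethylphenoxy)carbonyl]-2-methoxy-4-methylbenzoic acid
Conditions: H2 (1 atm), Pd/C, EtOAc–THF, rt
Reagents that add atoms: none
Why: Catalytic hydrogenolysis of the two benzylic C–O bonds under neutral conditions; the aryl ester and the methyl ether are not benzylic and should remain.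

Step 6
Reactants: 8 2,2'-dideoxysquamatic acid
Product: 9 squamatic acid
Conditions: Pd(OAc)2 (20 mol%), KOAc (4 equiv), benzoquinone (40 mol%), O2 (1 atm), DMA, 115 °C; then 1 M HCl, crystallisation
Reagents that add atoms: dioxygen, O=O
Why: Proposed new method: each potassium carboxylate (on C3 and on C1') binds divalent palladium and delivers it to its single ortho C–H bond by acetate-assisted concerted metalation–deprotonation, giving a five-membered palladacycle at C2 and at C2'. The aryl–palladium bond is then oxygenated by O2, the C–O bond forms, and protonolysis releases the phenol and returns divalent palladium, with benzoquinone as a ligand that speeds turnover. The closest known reaction type is the Pd(OAc)2/KOAc/benzoquinone/O2 ortho-hydroxylation of benzoic acids, established for one acid per molecule and for ortho C–H bonds with a free neighbouring position; here it must act twice in one molecule and at C–H bonds substituted on both sides. No ring of the target is closed (the palladacycles are transient) and no stereocentre is formed. The step needs site selectivity, which the substrate secures because the second ortho position of each acid is occupied (C4 by OCH3, C6' by CH3) and C5–H and C5'–H have no carboxylate beside them. C2–H lies between two carbonyl-bearing carbons and should be the most acidic ring C–H, which favours its deprotonative metalation, while C2'–H is crowded only by a methyl group. The step also needs chemoselectivity over palladation of the C6' methyl group (a six-membered palladacycle, expected to be less favoured) and over loss of CO2, which the carboxylate salt form is meant to hold back.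

## Compound list

1 | 4-methoxy-2-methylbenzoic acid | COc1ccc(C(=O)O)c(C)c1 | starting material
2 | 5-bromo-4-methoxy-2-methylbenzoic acid | COc1cc(C)c(C(=O)O)cc1Br | intermediate
3 | 4-hydroxy-2,5-dimethylbenzoic acid | Cc1cc(C(=O)O)c(C)cc1O | starting material
4 | benzyl 4-hydroxy-2,5-dimethylbenzoate | Cc1cc(C(=O)OCc2ccccc2)c(C)cc1O | intermediate
5 | 5-bromo-4-methoxy-2-methylbenzoyl chloride | COc1cc(C)c(C(=O)Cl)cc1Br | intermediate
6 | benzyl 4-[(5-bromo-4-methoxy-2-methylbenzoyl)oxy]-2,5-dimethylbenzoate | COc1cc(C)c(C(=O)Oc2cc(C)c(C(=O)OCc3ccccc3)cc2C)cc1Br | intermediate
7 | benzyl 5-({4-[(benzyloxy)carbonyl]-2,5-dimethylphenoxy}carbonyl)-2-methoxy-4-methylbenzoate | COc1cc(C)c(C(=O)Oc2cc(C)c(C(=O)OCc3ccccc3)cc2C)cc1C(=O)OCc1ccccc1 | intermediate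
8 | 2,2'-dideoxysquamatic acid, 5-[(4-carboxy-2,5-dimethylphenoxy)carbonyl]-2-methoxy-4-methylbenzoic acid | COc1cc(C)c(C(=O)Oc2cc(C)c(C(=O)O)cc2C)cc1C(=O)O | intermediate
9 | squamatic acid, 3-[(4-carboxy-3-hydroxy-2,5-dimethylphenoxy)carbonyl]-2-hydroxy-6-methoxy-4-methylbenzoic acid | COc1cc(C)c(C(=O)Oc2cc(C)c(C(=O)O)c(O)c2C)c(O)c1C(=O)O | target

## Step count and least certain steps

Total step count: 6. Longest linear sequence: 5 steps (steps 1, 3, 4, 5, 6, or equally steps 2, 3, 4, 5, 6).

**Step 6 (key step).**
- What may go wrong: the catalyst may stall after the first hydroxylation, because the salicylate formed chelates divalent palladium more firmly than the remaining carboxylate. Metalation at the flanked C–H bonds may fail, with palladation of the C6' methyl group and lactonisation taking over. The salicylic acid units may lose CO2 at 115 °C. Acetate or phenoxide may cleave the depside ester.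
- Fallback (known chemistry, sets out from 1, returns at 9): the phenolic oxygens are no longer introduced on the depside. Acid 1 is hydroxylated with Pd(OAc)2, KOAc, benzoquinone and O2 in DMA at its only ortho C–H bond, which has a hydrogen-bearing neighbour and so falls within the established scope, giving 2-hydroxy-4-methoxy-6-methylbenzoic acid F1. Benzylation (BnBr, KHCO3, DMF) gives benzyl 2-hydroxy-4-methoxy-6-methylbenzoate F2. Magnesium-mediated ortho-formylation (MgCl2, Et3N, paraformaldehyde, MeCN, reflux) can attack only C3, the one free position ortho to the phenol, and should give benzyl 3-formyl-2-hydroxy-4-methoxy-6-methylbenzoate F3. Hydrogenolysis (H2, Pd/C, EtOAc, stopped after one equivalent) should give 3-formyl-2-hydroxy-4-methoxy-6-methylbenzoic acid F4. Commercial 2,4-dihydroxy-3,6-dimethylbenzoic acid F5 is benzylated at the carboxyl (BnBr, KHCO3, DMF) to benzyl 2,4-dihydroxy-3,6-dimethylbenzoate F6. F4 and F6 are condensed with trifluoroacetic anhydride in toluene at room temperature, the classical depside condensation; the C2' hydroxyl of F6 is hydrogen-bonded to its ester and hindered, so the C4' hydroxyl should be acylated. This gives benzyl 4-[(3-formyl-2-hydroxy-4-methoxy-6-methylbenzoyl)oxy]-2-hydroxy-3,6-dimethylbenzoate F7. Pinnick oxidation (NaClO2, NaH2PO4, sulfamic acid as hypochlorite scavenger) should give 3-({4-[(benzyloxy)carbonyl]-3-hydroxy-2,5-dimethylphenoxy}carbonyl)-2-hydroxy-6-methoxy-4-methylbenzoic acid F8. Hydrogenolysis (H2, Pd/C) then gives 9.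

**Step 4.**
- What may go wrong: alcoholysis of the depside ester by benzyl alcohol under the hot, basic conditions, or slow oxidative addition at the electron-rich bromide ortho to OCH3, followed by catalyst decomposition.
- Fallback (sets out from 2, returns at 7): the carbonylation is moved ahead of the esterification, so no aryl ester is present when alcohol and base are hot. Bromo acid 2 is carbonylated (Pd(OAc)2, Xantphos, CO, BnOH, Et3N in excess, toluene, 80 °C) to 5-[(benzyloxy)carbonyl]-4-methoxy-2-methylbenzoic acid F9. F9 is then coupled with phenol 4 by Steglich esterification (EDC·HCl, DMAP, CH2Cl2) to give 7.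

**Step 2.**
- What may go wrong: competing alkylation of the phenol, giving ether and doubly benzylated material, if the base strength or temperature is not well controlled.
- Fallback (sets out from 3, returns at 4): the phenol is masked first, so no selectivity is needed. Acetylation (Ac2O, pyridine, aqueous work-up) gives 4-acetoxy-2,5-dimethylbenzoic acid F10. Benzylation (BnBr, KHCO3, DMF) gives benzyl 4-acetoxy-2,5-dimethylbenzoate F11. Aminolysis of the aryl acetate with pyrrolidine in CH2Cl2 at 0 °C, which should leave the benzyl benzoate alone, gives 4.

## Further compounds

F1 | step 6 | 2-hydroxy-4-methoxy-6-methylbenzoic acid | COc1cc(C)c(C(=O)O)c(O)c1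
F2 | step 6 | benzyl 2-hydroxy-4-methoxy-6-methylbenzoate | COc1cc(C)c(C(=O)OCc2ccccc2)c(O)c1
F3 | step 6 | benzyl 3-formyl-2-hydroxy-4-methoxy-6-methylbenzoate | COc1cc(C)c(C(=O)OCc2ccccc2)c(O)c1C=O
F4 | step 6 | 3-formyl-2-hydroxy-4-methoxy-6-methylbenzoic acid | COc1cc(C)c(C(=O)O)c(O)c1C=O
F5 | step 6 | 2,4-dihydroxy-3,6-dimethylbenzoic acid | Cc1cc(O)c(C)c(O)c1C(=O)O
F6 | step 6 | benzyl 2,4-dihydroxy-3,6-dimethylbenzoate | Cc1cc(O)c(C)c(O)c1C(=O)OCc1ccccc1
F7 | step 6 | benzyl 4-[(3-formyl-2-hydroxy-4-methoxy-6-methylbenzoyl)oxy]-2-hydroxy-3,6-dimethylbenzoate | COc1cc(C)c(C(=O)Oc2cc(C)c(C(=O)OCc3ccccc3)c(O)c2C)c(O)c1C=O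
F8 | step 6 | 3-({4-[(benzyloxy)carbonyl]-3-hydroxy-2,5-dimethylphenoxy}carbonyl)-2-hydroxy-6-methoxy-4-methylbenzoic acid | COc1cc(C)c(C(=O)Oc2cc(C)c(C(=O)OCc3ccccc3)c(O)c2C)c(O)c1C(=O)O
F9 | step 4 | 5-[(benzyloxy)carbonyl]-4-methoxy-2-methylbenzoic acid | COc1cc(C)c(C(=O)O)cc1C(=O)OCc1ccccc1
F10 | step 2 | 4-acetoxy-2,5-dimethylbenzoic acid | CC(=O)Oc1cc(C)c(C(=O)O)cc1C
F11 | step 2 | benzyl 4-acetoxy-2,5-dimethylbenzoate | CC(=O)Oc1cc(C)c(C(=O)OCc2ccccc2)cc1C
A1 | alternative 1 | 3-(benzyloxy)-4-[(benzyloxy)carbonyl]-2,5-dimethylphenyl 3,5,7-trioxooctanoate | CC(=O)CC(=O)CC(=O)CC(=O)Oc1cc(C)c(C(=O)OCc2ccccc2)c(OCc2ccccc2)c1C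
A2 | alternative 1 | benzyl 2-(benzyloxy)-4-[(2,4-dihydroxy-6-methylbenzoyl)oxy]-3,6-dimethylbenzoate | Cc1cc(O)cc(O)c1C(=O)Oc1cc(C)c(C(=O)OCc2ccccc2)c(OCc2ccccc2)c1C
A3 | alternative 2 | 3-(benzyloxy)-4-iodo-2,5-dimethylphenyl 2-(benzyloxy)-3-iodo-4-methoxy-6-methylbenzoate | COc1cc(C)c(C(=O)Oc2cc(C)c(I)c(OCc3ccccc3)c2C)c(OCc2ccccc2)c1I
A4 | alternative 2 | squamatic acid 2,2'-di-O-benzyl ether | COc1cc(C)c(C(=O)Oc2cc(C)c(C(=O)O)c(OCc3ccccc3)c2C)c(OCc2ccccc2)c1C(=O)O
A5 | alternative 3 | benzyl 2-(benzyloxy)-4-(but-2-ynoyloxy)-3,6-dimethylbenzoate | CC#CC(=O)Oc1cc(C)c(C(=O)OCc2ccccc2)c(OCc2ccccc2)c1C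
A6 | alternative 3 | benzyl 2-[(benzyloxy)(trimethylsilyloxy)methylidene]-3-methoxybut-3-enoate (either double-bond geometry) | C=C(OC)C(C(=O)OCc1ccccc1)=C(OCc1ccccc1)O[Si](C)(C)C
A7 | alternative 3 | squamatic acid dibenzyl ester 2'-O-benzyl ether | COc1cc(C)c(C(=O)Oc2cc(C)c(C(=O)OCc3ccccc3)c(OCc3ccccc3)c2C)c(O)c1C(=O)OCc1ccccc1
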